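The constants come from no measurement; what happens was integrated by code.

In a one-step world, substrate would turn into target by the plain first-order step and nothing else, and that world is the zero of our scale.

    substrate + 2 target → 3 target (k1 = 0.0048 L² mol⁻² min⁻¹, Ea1 = 63.0 kJ mol⁻¹)
    substrate → target (k2 = 5.4 × 10⁻⁴ min⁻¹, Ea2 = 91.0 kJ mol⁻¹)
    substrate → decomposition product (k3 = 1.2 × 10⁻⁵ min⁻¹, Ea3 = 109 kJ mol⁻¹)
    target → over-reaction product (k4 = 0.0014 min⁻¹, Ea4 = 93.0 kJ mol⁻¹)
    (constants at 0 °C)

| flask | substrate | temperature | time | remark |
|---|---|---|---|---|
| Wednesday's | 3.0 M | −15 °C | 3.0 h |  |
| Sunday's | 3.0 M |  | 3.0 h | at −15 °C until 50 min, from then on at 15 °C |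
| Thursday's | 3.0 M | 15 °C | 3.0 h |  |
| Tuesday's | 3.0 M | 0 °C | 3.0 h |  |

- which flask leads in amount of target, in percent of the substrate charged ("all alike" within 1.5 percentage points) (Wednesday's / Sunday's / Thursday's / Tuesday's / all alike)
- how much target is there at the end, in percent of the substrate charged: Wednesday's
- how much target is there at the end, in percent of the substrate charged: Sunday's
- how much target is there at the end, in percent of the substrate charged: Thursday's
- how much target is there at the end, in percent of the substrate charged: Tuesday's

- two of one species on the left: rate k times its square, two consumed each time
- constants are those at 0 °C; use the activation energies for any other temperature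

The first line of the scheme takes us off that zero. The autocatalytic step goes with the square of c(target), so at the start, with c(target) at zero, it stands still and the plain step has to seed it. The two steps run equally fast once c(target) reaches the square root of the plain constant over the autocatalytic one. In Thursday's, at 15 °C, the plain step on a full c(substrate) takes 0.591 h to get there. That time, one over c(substrate) times the root of the product of the two constants, is the fuse, or induction time.

Both constants rise with temperature, so the fuse shortens as the flask warms. Tuesday's has 3.45 h and Wednesday's 24.7 h. Wednesday's spends 0.121 of its fuse in 3.0 h, so it should stay at the zero of the scale, with the plain step giving 0.943 % of target. Tuesday's spends 0.870 of its fuse, so we expect somewhat over the plain 9.26 %.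

Thursday's has 5.08 fuses, so it burns, and over-reaction then eats the target. Sunday's spends 0.0337 of the cold fuse before the change and then has 3.67 warm fuses, fewer than Thursday's. It should burn later and so keep more target, but our reckoning gives no figure for these two flasks.

The forecast names Sunday's, with 0.94 % for Wednesday's, 45.5 % for Sunday's, 27 % for Thursday's and 10.4 % for Tuesday's, holding that “its cold first 50 minutes simply delay that same burst”.

The flasks give 0.936 %, 45.3 %, 26.0 % and 10.2 % in that order, so Sunday's leads. Sunday's reaches a conversion of 30.0 % of its substrate at 1.64 h and Thursday's at 0.817 h. Counted from the change, Sunday's takes 0.807 h, which is 1.37 fuses against 1.38 in Thursday's, so the cold stretch of Sunday's shows up as a plain delay of the warm flask.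

Wednesday's charge at 10 °C has a fuse of 1.04 h, so 3.0 h holds 2.88 fuses and that flask should burn. It ends with 2.98 % of substrate and 63.2 % of target.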